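**Strategy.** Everything rests on closing the flavan pyran ring last, through its C4–C4a bond. Until then the A ring is a 4-alkyl-3,5-bis(benzyloxy)phenyl ether whose two free ring carbons (future C4a and C8) are equivalent, so Friedel–Crafts opening of a terminal epoxide by this ring can only deliver the C6-linked flavan. One operation forms the C4–C4a bond, the pyran ring and the free 3-hydroxyl while C2 and C3 stay untouched. The precursor is the nona-O-benzyl tetrahydrofuran ketone whose A-ring oxygen carries an (S)-aryl[(2R)-oxiranyl]methyl group, made from the core phenol and a Sharpless epoxy alcohol. The core comes from a rhodium-catalysed arylation, an Evans aldol and an oxocarbenium reduction.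

Key step: step 19

Remark: the target has nine phenolic hydroxyls, so 28 and 29 are nona-O-benzyl compounds and step 20 removes nine benzyl groups; C3 of 11–15 is carried as an epimer mixture because step 10 sets it under thermodynamic control.

Step 1
Reactants: 1 2',4'-dihydroxyacetophenone
Product: 2 1-[2,4-bis(benzyloxy)phenyl]ethan-1-one
Conditions: BnBr, K2CO3, DMF, 60 °C
Reagents that add atoms: benzyl bromide BrCc1ccccc1
Why: Williamson etherification of both phenols, with warming for the chelated 2'-OH; no stereocentre is involved.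

Step 2
Reactants: 3 2,4,6-trihydroxybenzaldehyde
Product: 4 4-(allyloxy)-2,6-dihydroxybenzaldehyde
Conditions: allyl bromide (1.05 equiv), NaHCO3, DMF, 40 °C
Reagents that add atoms: allyl bromide C=CCBr
Why: Williamson mono-alkylation; the 4-OH is the most acidic and the only hydroxyl not hydrogen-bonded to the formyl group, so hydrogencarbonate should ionise it selectively and leave the ring symmetric.

Step 3
Reactants: 4 4-(allyloxy)-2,6-dihydroxybenzaldehyde
Product: 5 4-(allyloxy)-2,6-bis(benzyloxy)benzaldehyde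
Conditions: BnBr, K2CO3, DMF, 70 °C
Reagents that add atoms: benzyl bromide BrCc1ccccc1
Why: Williamson etherification of the two equivalent chelated ortho phenols under forcing carbonate conditions.

Step 4
Reactants: 2 1-[2,4-bis(benzyloxy)phenyl]ethan-1-one; 5 4-(allyloxy)-2,6-bis(benzyloxy)benzaldehyde
Product: 6 (E)-3-[4-(allyloxy)-2,6-bis(benzyloxy)phenyl]-1-[2,4-bis(benzyloxy)phenyl]prop-2-en-1-one
Conditions: KOH, EtOH/THF, rt
Reagents that add atoms: none
Why: Claisen–Schmidt condensation of a methyl ketone with a non-enolisable aldehyde; dehydration of the aldol should give the conjugated E-enone.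

Step 5
Reactants: 6 (E)-chalcone; 7 [4-(benzyloxy)phenyl]boronic acid
Product: 8 (3S)-3-[4-(allyloxy)-2,6-bis(benzyloxy)phenyl]-1-[2,4-bis(benzyloxy)phenyl]-3-[4-(benzyloxy)phenyl]propan-1-one
Conditions: [Rh(OH)((R)-binap)]2 (3 mol %), 7 (2.5 equiv), dioxane/H2O 10:1, 50 °C
Reagents that add atoms: none
Why: Hayashi–Miyaura rhodium-catalysed asymmetric 1,4-addition; by the quadrant model the (R)-BINAP–Rh–aryl species should add the aryl group to the Re face of C3 of the E-enone, which sets the (S) diarylmethine centre.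

Step 6
Reactants: 9 (4R)-4-benzyl-1,3-oxazolidin-2-one
Product: 10 (4R)-4-benzyl-3-(bromoacetyl)-1,3-oxazolidin-2-one
Conditions: n-BuLi, THF, −78 °C; BrCH2COBr, −78 → 0 °C
Reagents that add atoms: bromoacetyl bromide O=C(Br)CBr
Why: N-acylation of the lithiated oxazolidinone by the acid bromide; the auxiliary stereocentre is not touched.

Step 7
Reactants: 8 (3S)-β,β-diaryl ketone; 10 (4R)-4-benzyl-3-(bromoacetyl)-1,3-oxazolidin-2-one
Product: 11 (4R)-4-benzyl-3-{(4S)-4-[4-(allyloxy)-2,6-bis(benzyloxy)phenyl]-3-[2,4-bis(benzyloxy)benzoyl]-4-[4-(benzyloxy)phenyl]butanoyl}-1,3-oxazolidin-2-one (C3 epimer mixture)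
Conditions: LiHMDS (1.05 equiv), THF, −78 °C; then 10, −78 → −30 °C
Reagents that add atoms: none
Why: SN2 alkylation of the lithium enolate of 8 (its only enolisable position) by the activated α-bromo imide; the new centre C3 need not be controlled here because step 10 equilibrates it.

Step 8
Reactants: 11 γ-keto imide; 12 4-(benzyloxy)benzaldehyde
Product: 14 (4R)-4-benzyl-3-[(2R,4S)-4-[4-(allyloxy)-2,6-bis(benzyloxy)phenyl]-3-[2,4-bis(benzyloxy)benzoyl]-4-[4-(benzyloxy)phenyl]-2-{(R)-[4-(benzyloxy)phenyl](hydroxy)methyl}butanoyl]-1,3-oxazolidin-2-one (C3 epimer mixture), via boron enolate 13 (not isolated)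
Conditions: Bu2BOTf, i-Pr2NEt, CH2Cl2, −78 → 0 °C; 12, −78 → 0 °C; pH 7 buffer, MeOH, H2O2
Reagents that add atoms: none
Why: Evans syn-aldol through the (Z)-boron enolate of the imide methylene and a Zimmerman–Traxler transition state; the (R)-benzyl auxiliary should direct attack to the aldehyde Re face and set both the α-carbon and the carbinol as (R), the future tetrahydrofuran C4 and C5 in a 4,5-trans relationship.

Step 9
Reactants: 14 syn-aldol imide
Product: 15 (2R,4S)-4-[4-(allyloxy)-2,6-bis(benzyloxy)phenyl]-3-[2,4-bis(benzyloxy)benzoyl]-4-[4-(benzyloxy)phenyl]-2-{(R)-[4-(benzyloxy)phenyl](hydroxy)methyl}-N-methoxy-N-methylbutanamide (C3 epimer mixture)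
Conditions: MeNHOMe·HCl, AlMe3, CH2Cl2, −20 → 0 °C
Reagents that add atoms: N,O-dimethylhydroxylamine hydrochloride CNOC.Cl
Why: Aluminium amide transamination of a β-hydroxy imide to the Weinreb amide, assisted by the β-alkoxide, should release the auxiliary without touching the two stereocentres set in step 8.

Step 10
Reactants: 15 γ-hydroxy keto Weinreb amide
Product: 17 (2R,3R,4R,5S)-4-{(S)-[4-(allyloxy)-2,6-bis(benzyloxy)phenyl][4-(benzyloxy)phenyl]methyl}-5-[2,4-bis(benzyloxy)phenyl]-2-[4-(benzyloxy)phenyl]-N-methoxy-N-methyloxolane-3-carboxamide, via cyclic methyl ketal 16 (not isolated)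
Conditions: PPTS, MeOH/CH2Cl2, 40 °C; evaporate; Et3SiH, BF3·OEt2, CH2Cl2, −78 → −40 °C
Reagents that add atoms: none
Why: Acid-catalysed ketalisation of the γ-hydroxy aryl ketone lets C3 (oxolane C4) equilibrate through the cyclic enol ether to the ketal with the C3 and C4 substituents trans, and the reduction of the 2-aryl oxocarbenium ion then delivers hydride anti to the C3 substituent, giving the 2,3-cis aryl ether centre as in hemiketal reductions of tetrahydrofuran lignans.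

Step 11
Reactants: 18 4-bromobenzene-1,3-diol
Product: 19 2,4-bis(benzyloxy)-1-bromobenzene
Conditions: BnBr, K2CO3, DMF, 60 °C
Reagents that add atoms: benzyl bromide BrCc1ccccc1
Why: Williamson etherification of both phenols.

Step 12
Reactants: 17 oxolane Weinreb amide; 19 2,4-bis(benzyloxy)-1-bromobenzene
Product: 21 [2,4-bis(benzyloxy)phenyl]{(2R,3R,4R,5S)-4-{(S)-[4-(allyloxy)-2,6-bis(benzyloxy)phenyl][4-(benzyloxy)phenyl]methyl}-5-[2,4-bis(benzyloxy)phenyl]-2-[4-(benzyloxy)phenyl]oxolan-3-yl}methanone, via aryllithium 20 (not isolated)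
Conditions: 19, n-BuLi, THF, −78 °C; then 17, −78 → −20 °C; aq. NH4Cl
Reagents that add atoms: none
Why: Bromine–lithium exchange followed by Weinreb ketone synthesis; the chelated tetrahedral adduct should stop at the ketone, and the α-centre keeps the configuration that is trans to both neighbours and therefore also the thermodynamic one.

Step 13
Reactants: 21 allyl-protected tetrahydrofuran ketone
Product: 22 [2,4-bis(benzyloxy)phenyl]{(2R,3R,4R,5S)-4-{(S)-[2,6-bis(benzyloxy)-4-hydroxyphenyl][4-(benzyloxy)phenyl]methyl}-5-[2,4-bis(benzyloxy)phenyl]-2-[4-(benzyloxy)phenyl]oxolan-3-yl}methanone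
Conditions: Pd(PPh3)4 (5 mol %), morpholine, THF, rt
Reagents that add atoms: none
Why: Palladium(0)-catalysed deallylation through a π-allyl complex trapped by morpholine should free only the A-ring 4-hydroxyl and leave benzyl ethers, ketone and ring ethers intact.

Step 14
Reactants: 23 (E)-4-hydroxycinnamic acid (p-coumaric acid)
Product: 24 benzyl (E)-3-[4-(benzyloxy)phenyl]prop-2-enoate
Conditions: BnBr (2.3 equiv), K2CO3, DMF, 60 °C
Reagents that add atoms: benzyl bromide BrCc1ccccc1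
Why: Williamson etherification and carboxylate alkylation in one operation.

Step 15
Reactants: 24 benzyl (E)-3-[4-(benzyloxy)phenyl]prop-2-enoate
Product: 25 (E)-3-[4-(benzyloxy)phenyl]prop-2-en-1-ol
Conditions: DIBAL-H (2.2 equiv), CH2Cl2, −78 °C; Rochelle salt
Reagents that add atoms: none
Why: 1,2-Reduction of the enoate by DIBAL-H should give the allylic alcohol with the E-alkene intact.

Step 16
Reactants: 25 (E)-3-[4-(benzyloxy)phenyl]prop-2-en-1-ol
Product: 26 {(2R,3R)-3-[4-(benzyloxy)phenyl]oxiran-2-yl}methanol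
Conditions: Ti(Oi-Pr)4 (10 mol %), D-(−)-DIPT (12 mol %), t-BuOOH, 4 Å MS, CH2Cl2, −20 °C
Reagents that add atoms: tert-butyl hydroperoxide CC(C)(C)OO
Why: Sharpless asymmetric epoxidation; the D-(−)-tartrate ligand should give the (2R,3R) epoxy alcohol (the mirror image of the L-(+)-tartrate outcome for E-cinnamyl alcohols), and the catalytic, sieve-dried protocol is chosen because this electron-rich epoxide is acid-sensitive.

Step 17
Reactants: 22 core phenol; 26 {(2R,3R)-3-[4-(benzyloxy)phenyl]oxiran-2-yl}methanol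
Product: 27 the 4-O-{(1S,2R)-1-[4-(benzyloxy)phenyl]-2,3-dihydroxypropyl} ether of 22
Conditions: Cs2CO3 (0.5 equiv), 26 (1.5 equiv), DMF, 60 °C
Reagents that add atoms: none
Why: Phenoxide SN2 opening of the 2,3-epoxy alcohol at the benzylic C3 with inversion (3R to S) while C2 keeps its oxygen and configuration, the known regiochemistry of aryloxide additions to trans-3-arylglycidols.

Step 18
Reactants: 27 aryloxy diol
Product: 28 the 4-O-{(S)-[4-(benzyloxy)phenyl][(2R)-oxiran-2-yl]methyl} ether of 22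
Conditions: PPh3, DIAD, THF, 0 °C → rt
Reagents that add atoms: none
Why: Mitsunobu cyclodehydration of a terminal 1,2-diol; the primary hydroxyl is activated and displaced by the secondary oxygen, so the oxirane forms with retention at the secondary carbon under neutral conditions.

Step 19
Reactants: 28 nona-O-benzyl aryl glycidyl ether
Product: 29 [2,4-bis(benzyloxy)phenyl]{(2R,3R,4R,5S)-4-{(S)-[(2S,3R)-5,7-bis(benzyloxy)-2-[4-(benzyloxy)phenyl]-3-hydroxy-3,4-dihydro-2H-chromen-6-yl][4-(benzyloxy)phenyl]methyl}-5-[2,4-bis(benzyloxy)phenyl]-2-[4-(benzyloxy)phenyl]oxolan-3-yl}methanone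
Conditions: AuCl3 (5 mol %), AgOTf (15 mol %), CH2Cl2, −20 → 0 °C
Reagents that add atoms: none
Why: The Lewis acid coordinates the oxirane oxygen and the A ring attacks the unsubstituted epoxide carbon through one of its two free ring carbons, which lie ortho to the ether oxygen and are activated by three oxygen substituents; loss of a proton from the arenium ion gives the chroman and leaves the epoxide oxygen as the 3-hydroxyl. The closest known reaction type is the gold(III)- or HFIP-promoted intramolecular Friedel–Crafts epoxide–arene cyclisation of aryl glycidyl ethers to chroman-3-ols. The pyran ring closes in the 6-endo-tet mode at the primary carbon, the 5-exo alternative requiring attack at the secondary oxirane carbon, which is hindered and inductively deactivated by the neighbouring aryloxy-bearing carbon. No stereocentre is formed: flavan C2 and C3 are carried over from 28 because no bond to either carbon is broken, which keeps the 2,3-trans (2S,3R) arrangement. Attachment at C6 rather than C8 needs no control because the two nucleophilic carbons of the 4-alkyl-3,5-bis(benzyloxy)phenyl ether are equivalent, and the catalytic acid and low temperature are chosen to spare the benzylic C2–O1 and C5–O1 bonds of the tetrahydrofuran and the benzylic C2–O1 bond of the new flavan.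

Step 20
Reactants: 29 nona-O-benzyl target
Product: 30 (2,4-dihydroxyphenyl)[(2R,3R,4R,5S)-5-(2,4-dihydroxyphenyl)-2-(4-hydroxyphenyl)-4-{(S)-(4-hydroxyphenyl)[(2S,3R)-3,5,7-trihydroxy-2-(4-hydroxyphenyl)-3,4-dihydro-2H-chromen-6-yl]methyl}oxolan-3-yl]methanone
Conditions: H2 (1 atm), Pd(OH)2/C, EtOAc/MeOH, rt
Reagents that add atoms: none
Why: Hydrogenolysis of the nine benzyl ethers under mild pressure, conditions under which 2-aryl cyclic ethers of flavan and lignan type and ortho-hydroxyaryl ketones normally survive.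

**Compound list**

1 | 2',4'-dihydroxyacetophenone | CC(=O)c1ccc(O)cc1O | starting material
2 | 1-[2,4-bis(benzyloxy)phenyl]ethan-1-one | CC(=O)c1ccc(OCc9ccccc9)cc1OCc9ccccc9 | intermediate
3 | 2,4,6-trihydroxybenzaldehyde | O=Cc1c(O)cc(O)cc1O | starting material
4 | 4-(allyloxy)-2,6-dihydroxybenzaldehyde | O=Cc1c(O)cc(OCC=C)cc1O | intermediate
5 | 4-(allyloxy)-2,6-bis(benzyloxy)benzaldehyde | O=Cc1c(OCc9ccccc9)cc(OCC=C)cc1OCc9ccccc9 | intermediate
6 | (E)-3-[4-(allyloxy)-2,6-bis(benzyloxy)phenyl]-1-[2,4-bis(benzyloxy)phenyl]prop-2-en-1-one | O=C(/C=C/c1c(OCc9ccccc9)cc(OCC=C)cc1OCc9ccccc9)c1ccc(OCc9ccccc9)cc1OCc9ccccc9 | intermediate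
7 | [4-(benzyloxy)phenyl]boronic acid | OB(O)c1ccc(OCc9ccccc9)cc1 | starting material
8 | (3S)-3-[4-(allyloxy)-2,6-bis(benzyloxy)phenyl]-1-[2,4-bis(benzyloxy)phenyl]-3-[4-(benzyloxy)phenyl]propan-1-one | O=C(C[C@@H](c1ccc(OCc9ccccc9)cc1)c1c(OCc9ccccc9)cc(OCC=C)cc1OCc9ccccc9)c1ccc(OCc9ccccc9)cc1OCc9ccccc9 | intermediate
9 | (4R)-4-benzyl-1,3-oxazolidin-2-one | O=C1N[C@H](Cc2ccccc2)CO1 | starting material
10 | (4R)-4-benzyl-3-(bromoacetyl)-1,3-oxazolidin-2-one | O=C(CBr)N1[C@H](Cc2ccccc2)COC1=O | intermediate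
11 | (4R)-4-benzyl-3-{(4S)-4-[4-(allyloxy)-2,6-bis(benzyloxy)phenyl]-3-[2,4-bis(benzyloxy)benzoyl]-4-[4-(benzyloxy)phenyl]butanoyl}-1,3-oxazolidin-2-one (C3 epimer mixture) | O=C(CC(C(=O)c1ccc(OCc9ccccc9)cc1OCc9ccccc9)[C@@H](c1ccc(OCc9ccccc9)cc1)c1c(OCc9ccccc9)cc(OCC=C)cc1OCc9ccccc9)N1[C@H](Cc2ccccc2)COC1=O | intermediate
12 | 4-(benzyloxy)benzaldehyde | O=Cc1ccc(OCc9ccccc9)cc1 | starting material
13 | (Z)-dibutylboron enolate of 11 | CCCCB(CCCC)O/C(=C\C(C(=O)c1ccc(OCc9ccccc9)cc1OCc9ccccc9)[C@@H](c1ccc(OCc9ccccc9)cc1)c1c(OCc9ccccc9)cc(OCC=C)cc1OCc9ccccc9)N1[C@H](Cc2ccccc2)COC1=O | intermediate (not isolated)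
14 | (4R)-4-benzyl-3-[(2R,4S)-4-[4-(allyloxy)-2,6-bis(benzyloxy)phenyl]-3-[2,4-bis(benzyloxy)benzoyl]-4-[4-(benzyloxy)phenyl]-2-{(R)-[4-(benzyloxy)phenyl](hydroxy)methyl}butanoyl]-1,3-oxazolidin-2-one (C3 epimer mixture) | O=C([C@@H]([C@@H](O)c1ccc(OCc9ccccc9)cc1)C(C(=O)c1ccc(OCc9ccccc9)cc1OCc9ccccc9)[C@@H](c1ccc(OCc9ccccc9)cc1)c1c(OCc9ccccc9)cc(OCC=C)cc1OCc9ccccc9)N1[C@H](Cc2ccccc2)COC1=O | intermediate
15 | (2R,4S)-4-[4-(allyloxy)-2,6-bis(benzyloxy)phenyl]-3-[2,4-bis(benzyloxy)benzoyl]-4-[4-(benzyloxy)phenyl]-2-{(R)-[4-(benzyloxy)phenyl](hydroxy)methyl}-N-methoxy-N-methylbutanamide (C3 epimer mixture) | CON(C)C(=O)[C@@H]([C@@H](O)c1ccc(OCc9ccccc9)cc1)C(C(=O)c1ccc(OCc9ccccc9)cc1OCc9ccccc9)[C@@H](c1ccc(OCc9ccccc9)cc1)c1c(OCc9ccccc9)cc(OCC=C)cc1OCc9ccccc9 | intermediate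
16 | (2R,3R,4R)-4-{(S)-[4-(allyloxy)-2,6-bis(benzyloxy)phenyl][4-(benzyloxy)phenyl]methyl}-5-[2,4-bis(benzyloxy)phenyl]-2-[4-(benzyloxy)phenyl]-N,5-dimethoxy-N-methyloxolane-3-carboxamide (C5 anomers) | CON(C)C(=O)[C@@H]1[C@@H]([C@@H](c2ccc(OCc9ccccc9)cc2)c2c(OCc9ccccc9)cc(OCC=C)cc2OCc9ccccc9)C(OC)(c2ccc(OCc9ccccc9)cc2OCc9ccccc9)O[C@H]1c1ccc(OCc9ccccc9)cc1 | intermediate (not isolated)
17 | (2R,3R,4R,5S)-4-{(S)-[4-(allyloxy)-2,6-bis(benzyloxy)phenyl][4-(benzyloxy)phenyl]methyl}-5-[2,4-bis(benzyloxy)phenyl]-2-[4-(benzyloxy)phenyl]-N-methoxy-N-methyloxolane-3-carboxamide | CON(C)C(=O)[C@@H]1[C@@H]([C@@H](c2ccc(OCc9ccccc9)cc2)c2c(OCc9ccccc9)cc(OCC=C)cc2OCc9ccccc9)[C@@H](c2ccc(OCc9ccccc9)cc2OCc9ccccc9)O[C@H]1c1ccc(OCc9ccccc9)cc1 | intermediate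
18 | 4-bromobenzene-1,3-diol | Oc1ccc(Br)c(O)c1 | starting material
19 | 2,4-bis(benzyloxy)-1-bromobenzene | Brc1ccc(OCc9ccccc9)cc1OCc9ccccc9 | intermediate
20 | [2,4-bis(benzyloxy)phenyl]lithium | [Li]c1ccc(OCc9ccccc9)cc1OCc9ccccc9 | intermediate (not isolated)
21 | [2,4-bis(benzyloxy)phenyl]{(2R,3R,4R,5S)-4-{(S)-[4-(allyloxy)-2,6-bis(benzyloxy)phenyl][4-(benzyloxy)phenyl]methyl}-5-[2,4-bis(benzyloxy)phenyl]-2-[4-(benzyloxy)phenyl]oxolan-3-yl}methanone | O=C(c1ccc(OCc9ccccc9)cc1OCc9ccccc9)[C@@H]1[C@@H]([C@@H](c2ccc(OCc9ccccc9)cc2)c2c(OCc9ccccc9)cc(OCC=C)cc2OCc9ccccc9)[C@@H](c2ccc(OCc9ccccc9)cc2OCc9ccccc9)O[C@H]1c1ccc(OCc9ccccc9)cc1 | intermediate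
22 | [2,4-bis(benzyloxy)phenyl]{(2R,3R,4R,5S)-4-{(S)-[2,6-bis(benzyloxy)-4-hydroxyphenyl][4-(benzyloxy)phenyl]methyl}-5-[2,4-bis(benzyloxy)phenyl]-2-[4-(benzyloxy)phenyl]oxolan-3-yl}methanone | O=C(c1ccc(OCc9ccccc9)cc1OCc9ccccc9)[C@@H]1[C@@H]([C@@H](c2ccc(OCc9ccccc9)cc2)c2c(OCc9ccccc9)cc(O)cc2OCc9ccccc9)[C@@H](c2ccc(OCc9ccccc9)cc2OCc9ccccc9)O[C@H]1c1ccc(OCc9ccccc9)cc1 | intermediate
23 | (E)-4-hydroxycinnamic acid (p-coumaric acid) | OC(=O)/C=C/c1ccc(O)cc1 | starting material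
24 | benzyl (E)-3-[4-(benzyloxy)phenyl]prop-2-enoate | O=C(/C=C/c1ccc(OCc9ccccc9)cc1)OCc9ccccc9 | intermediate
25 | (E)-3-[4-(benzyloxy)phenyl]prop-2-en-1-ol | OC/C=C/c1ccc(OCc9ccccc9)cc1 | intermediate
26 | {(2R,3R)-3-[4-(benzyloxy)phenyl]oxiran-2-yl}methanol | OC[C@H]1O[C@@H]1c2ccc(OCc9ccccc9)cc2 | intermediate
27 | 4-O-{(1S,2R)-1-[4-(benzyloxy)phenyl]-2,3-dihydroxypropyl} ether of 22 | O=C(c1ccc(OCc9ccccc9)cc1OCc9ccccc9)[C@@H]1[C@@H]([C@@H](c2ccc(OCc9ccccc9)cc2)c2c(OCc9ccccc9)cc(O[C@@H](c4ccc(OCc9ccccc9)cc4)[C@H](O)CO)cc2OCc9ccccc9)[C@@H](c2ccc(OCc9ccccc9)cc2OCc9ccccc9)O[C@H]1c1ccc(OCc9ccccc9)cc1 | intermediate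
28 | 4-O-{(S)-[4-(benzyloxy)phenyl][(2R)-oxiran-2-yl]methyl} ether of 22 (key-step precursor) | O=C(c1ccc(OCc9ccccc9)cc1OCc9ccccc9)[C@@H]1[C@@H]([C@@H](c2ccc(OCc9ccccc9)cc2)c2c(OCc9ccccc9)cc(O[C@@H](c4ccc(OCc9ccccc9)cc4)[C@H]3CO3)cc2OCc9ccccc9)[C@@H](c2ccc(OCc9ccccc9)cc2OCc9ccccc9)O[C@H]1c1ccc(OCc9ccccc9)cc1 | intermediate
29 | nona-O-benzyl target with free flavan 3-hydroxyl (name as in step 19) | O=C(c1ccc(OCc9ccccc9)cc1OCc9ccccc9)[C@@H]1[C@@H]([C@@H](c2ccc(OCc9ccccc9)cc2)c2c(OCc9ccccc9)cc3c(c2OCc9ccccc9)C[C@@H](O)[C@H](c2ccc(OCc9ccccc9)cc2)O3)[C@@H](c2ccc(OCc9ccccc9)cc2OCc9ccccc9)O[C@H]1c1ccc(OCc9ccccc9)cc1 | intermediate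
30 | CNP0251055.1 (name as in step 20) | O=C(c1ccc(O)cc1O)[C@@H]1[C@@H]([C@@H](c2ccc(O)cc2)c2c(O)cc3c(c2O)C[C@@H](O)[C@H](c2ccc(O)cc2)O3)[C@@H](c2ccc(O)cc2O)O[C@H]1c1ccc(O)cc1 | target

**Totals.** Total step count: 20. Longest linear sequence: 14 steps (from 3 through steps 2, 3, 4, 5, 7, 8, 9, 10, 12, 13, 17, 18, 19, 20).

**Steps most likely to fail**

Step 19. Ionisation of a benzylic C–O bond may outrun the attack of the arene on the primary epoxide carbon. The bonds at risk are the aryl ether at the carbon that becomes flavan C2, activated by the para-benzyloxy group, and C2–O1 of the tetrahydrofuran. The result would be loss of the side chain or epimerisation. The fallback sets out from 22 and deactivates the B ring with a sulfonate. Commercial methyl (E)-4-hydroxycinnamate is tosylated (TsCl, Et3N) to methyl (E)-3-[4-(tosyloxy)phenyl]prop-2-enoate F1. DIBAL-H reduction gives (E)-3-[4-(tosyloxy)phenyl]prop-2-en-1-ol F2. Sharpless epoxidation with D-(−)-DIPT gives {(2R,3R)-3-[4-(tosyloxy)phenyl]oxiran-2-yl}methanol F3, a bench-stable epoxy alcohol. Opening by the phenoxide of 22 (Cs2CO3, DMF) gives the 4-O-{(1S,2R)-2,3-dihydroxy-1-[4-(tosyloxy)phenyl]propyl} ether of 22 F4. Mitsunobu closure gives the 4-O-{(S)-[(2R)-oxiran-2-yl][4-(tosyloxy)phenyl]methyl} ether of 22 F5. The same epoxide–arene cyclisation, now with a non-ionising benzylic ether, gives the 4'-O-tosyl octa-O-benzyl flavan F6. Sulfonate cleavage (KOH, MeOH/THF, 40 °C) gives the octa-O-benzyl compound with free 4'-hydroxyl F7, and hydrogenolysis as in step 20 returns to the route at 30.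

Step 5. Carbometalation of the di-ortho-substituted, electron-rich β-aryl enone may not take place, so that protodeboronation of 7 takes over, or the facial selectivity may be poor. The fallback sets out from 5 and uses an auxiliary-controlled cuprate addition. Knoevenagel–Doebner condensation (malonic acid, pyridine, piperidine) gives (E)-3-[4-(allyloxy)-2,6-bis(benzyloxy)phenyl]prop-2-enoic acid F8. The mixed pivalic anhydride and lithiated 9 give (4R)-3-{(E)-3-[4-(allyloxy)-2,6-bis(benzyloxy)phenyl]prop-2-enoyl}-4-benzyl-1,3-oxazolidin-2-one F9. Commercial 4-(benzyloxy)phenylmagnesium bromide with CuBr·SMe2 adds anti to the benzyl group of the chelated s-cis imide to give (4R)-3-{(3S)-3-[4-(allyloxy)-2,6-bis(benzyloxy)phenyl]-3-[4-(benzyloxy)phenyl]propanoyl}-4-benzyl-1,3-oxazolidin-2-one F10. MeNHOMe·HCl/AlMe3 gives (3S)-3-[4-(allyloxy)-2,6-bis(benzyloxy)phenyl]-3-[4-(benzyloxy)phenyl]-N-methoxy-N-methylpropanamide F11. Addition of aryllithium 20 comes back to the route at 8.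

Step 7. Proton transfer from the acidic α-bromo imide to the ketone enolate, or acyl transfer from the imide, may consume the enolate instead of SN2 alkylation. The fallback sets out from 8 and builds the imide in three operations. Alkylation of the same enolate with methyl bromoacetate gives methyl (4S)-4-[4-(allyloxy)-2,6-bis(benzyloxy)phenyl]-3-[2,4-bis(benzyloxy)benzoyl]-4-[4-(benzyloxy)phenyl]butanoate F12. Saponification (LiOH, THF/H2O) gives the corresponding butanoic acid F13. Activation as the mixed pivalic anhydride and acylation of 9 (Et3N, LiCl) comes back to the route at 11.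

**Further compounds**

F1 | step 19 | methyl (E)-3-[4-(tosyloxy)phenyl]prop-2-enoate | COC(=O)/C=C/c1ccc(OS(=O)(=O)c2ccc(C)cc2)cc1
F2 | step 19 | (E)-3-[4-(tosyloxy)phenyl]prop-2-en-1-ol | OC/C=C/c1ccc(OS(=O)(=O)c2ccc(C)cc2)cc1
F3 | step 19 | {(2R,3R)-3-[4-(tosyloxy)phenyl]oxiran-2-yl}methanol | OC[C@H]1O[C@@H]1c2ccc(OS(=O)(=O)c3ccc(C)cc3)cc2
F4 | step 19 | 4-O-{(1S,2R)-2,3-dihydroxy-1-[4-(tosyloxy)phenyl]propyl} ether of 22 | O=C(c1ccc(OCc9ccccc9)cc1OCc9ccccc9)[C@@H]1[C@@H]([C@@H](c2ccc(OCc9ccccc9)cc2)c2c(OCc9ccccc9)cc(O[C@@H](c4ccc(OS(=O)(=O)c5ccc(C)cc5)cc4)[C@H](O)CO)cc2OCc9ccccc9)[C@@H](c2ccc(OCc9ccccc9)cc2OCc9ccccc9)O[C@H]1c1ccc(OCc9ccccc9)cc1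
F5 | step 19 | 4-O-{(S)-[(2R)-oxiran-2-yl][4-(tosyloxy)phenyl]methyl} ether of 22 | O=C(c1ccc(OCc9ccccc9)cc1OCc9ccccc9)[C@@H]1[C@@H]([C@@H](c2ccc(OCc9ccccc9)cc2)c2c(OCc9ccccc9)cc(O[C@@H](c4ccc(OS(=O)(=O)c5ccc(C)cc5)cc4)[C@H]3CO3)cc2OCc9ccccc9)[C@@H](c2ccc(OCc9ccccc9)cc2OCc9ccccc9)O[C@H]1c1ccc(OCc9ccccc9)cc1
F6 | step 19 | analogue of 29 with a 4'-O-tosyl group on the flavan B ring in place of the benzyl ether | O=C(c1ccc(OCc9ccccc9)cc1OCc9ccccc9)[C@@H]1[C@@H]([C@@H](c2ccc(OCc9ccccc9)cc2)c2c(OCc9ccccc9)cc3c(c2OCc9ccccc9)C[C@@H](O)[C@H](c2ccc(OS(=O)(=O)c5ccc(C)cc5)cc2)O3)[C@@H](c2ccc(OCc9ccccc9)cc2OCc9ccccc9)O[C@H]1c1ccc(OCc9ccccc9)cc1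
F7 | step 19 | analogue of 29 with a free 4'-hydroxyl on the flavan B ring (octa-O-benzyl) | O=C(c1ccc(OCc9ccccc9)cc1OCc9ccccc9)[C@@H]1[C@@H]([C@@H](c2ccc(OCc9ccccc9)cc2)c2c(OCc9ccccc9)cc3c(c2OCc9ccccc9)C[C@@H](O)[C@H](c2ccc(O)cc2)O3)[C@@H](c2ccc(OCc9ccccc9)cc2OCc9ccccc9)O[C@H]1c1ccc(OCc9ccccc9)cc1
F8 | step 5 | (E)-3-[4-(allyloxy)-2,6-bis(benzyloxy)phenyl]prop-2-enoic acid | OC(=O)/C=C/c1c(OCc9ccccc9)cc(OCC=C)cc1OCc9ccccc9
F9 | step 5 | (4R)-3-{(E)-3-[4-(allyloxy)-2,6-bis(benzyloxy)phenyl]prop-2-enoyl}-4-benzyl-1,3-oxazolidin-2-one | O=C(/C=C/c1c(OCc9ccccc9)cc(OCC=C)cc1OCc9ccccc9)N1[C@H](Cc2ccccc2)COC1=O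
F10 | step 5 | (4R)-3-{(3S)-3-[4-(allyloxy)-2,6-bis(benzyloxy)phenyl]-3-[4-(benzyloxy)phenyl]propanoyl}-4-benzyl-1,3-oxazolidin-2-one | O=C(C[C@@H](c1ccc(OCc9ccccc9)cc1)c1c(OCc9ccccc9)cc(OCC=C)cc1OCc9ccccc9)N1[C@H](Cc2ccccc2)COC1=O
F11 | step 5 | (3S)-3-[4-(allyloxy)-2,6-bis(benzyloxy)phenyl]-3-[4-(benzyloxy)phenyl]-N-methoxy-N-methylpropanamide | CON(C)C(=O)C[C@@H](c1ccc(OCc9ccccc9)cc1)c1c(OCc9ccccc9)cc(OCC=C)cc1OCc9ccccc9
F12 | step 7 | methyl (4S)-4-[4-(allyloxy)-2,6-bis(benzyloxy)phenyl]-3-[2,4-bis(benzyloxy)benzoyl]-4-[4-(benzyloxy)phenyl]butanoate (C3 epimer mixture) | COC(=O)CC(C(=O)c1ccc(OCc9ccccc9)cc1OCc9ccccc9)[C@@H](c1ccc(OCc9ccccc9)cc1)c1c(OCc9ccccc9)cc(OCC=C)cc1OCc9ccccc9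
F13 | step 7 | (4S)-4-[4-(allyloxy)-2,6-bis(benzyloxy)phenyl]-3-[2,4-bis(benzyloxy)benzoyl]-4-[4-(benzyloxy)phenyl]butanoic acid (C3 epimer mixture) | OC(=O)CC(C(=O)c1ccc(OCc9ccccc9)cc1OCc9ccccc9)[C@@H](c1ccc(OCc9ccccc9)cc1)c1c(OCc9ccccc9)cc(OCC=C)cc1OCc9ccccc9
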